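Ring B carries oxygen at C6 next to the branched C7. It is therefore read as the adduct of a C5=C6–C7=C8 2-silyloxydiene and a C9=C10 isopropenyl ketone, whose methyl becomes C14 and whose carbonyl becomes the C1 oxygen. Because C1–C4 tie C10 to C5, one thermal intramolecular Diels–Alder reaction forms C5–C10 and C8–C9, closes rings A and B, and sets C5 and C10 from the lone C3 stereocentre. The precursor is an open-chain (S)-trienone with a C3 silyl ether, a C4 dioxolane and a (Z)-triethylsilyl enol ether. Its enone is released last, from a Weinreb amide, so that enol silylation meets a single ketone.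

Key step: step 13

Remark on the chemistry: eudesmane numbering (C1–C15) is used for all compounds, open-chain ones included; carbinol centres that are oxidised in the following step (C4 in 5, C6 in 13) are carried as epimer mixtures; TBS = tert-butyldimethylsilyl, TES = triethylsilyl, TBDPS = tert-butyldiphenylsilyl.

Step 1
Reactants: 1 (S)-3-hydroxy-γ-butyrolactone
Product: 2 (S)-3-(TBS-oxy)-γ-butyrolactone
Conditions: TBSCl, imidazole, DMF, 0 °C to rt
Reagents that add atoms: tert-butyldimethylsilyl chloride, CC(C)(C)[Si](C)(C)Cl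
Why: Standard imidazole-mediated silylation of a secondary alcohol, mild enough to avoid β-elimination to the butenolide, protects the chiral-pool C3 oxygen without touching its configuration.

Step 2
Reactants: 2 (S)-3-(TBS-oxy)-γ-butyrolactone
Product: 3 (3S)-3-(TBS-oxy)-4-hydroxy-N-methoxy-N-methylbutanamide
Conditions: MeNHOMe·HCl, AlMe3, CH2Cl2, 0 °C to rt; aq. potassium sodium tartrate work-up
Reagents that add atoms: N,O-dimethylhydroxylamine hydrochloride, CNOC.Cl
Why: Weinreb aminolysis of a lactone with the weakly basic aluminium amide attacks only the acyl carbon C1, so the ring opens to the C1 Weinreb amide and the free C4 hydroxyl while C3 stays untouched.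

Step 3
Reactants: 3 (3S)-3-(TBS-oxy)-4-hydroxy-N-methoxy-N-methylbutanamide
Product: 4 (3S)-3-(TBS-oxy)-N-methoxy-N-methyl-4-oxobutanamide
Conditions: Dess–Martin periodinane, CH2Cl2, 0 °C to rt, used at once
Reagents that add atoms: none
Why: Dess–Martin oxidation takes the primary alcohol to the aldehyde under nearly neutral conditions, which forestalls relactonisation, silyl migration and epimerisation of the α-silyloxy aldehyde.

Step 4
Reactants: 4 (3S)-3-(TBS-oxy)-N-methoxy-N-methyl-4-oxobutanamide
Product: 5 (3S)-3-(TBS-oxy)-4-hydroxy-N-methoxy-N-methylhept-6-enamide (both C4 epimers)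
Conditions: allylboronic acid pinacol ester, CH2Cl2, rt; aq. NaHCO3 work-up
Reagents that add atoms: allylboronic acid pinacol ester, C=CCB1OC(C)(C)C(C)(C)O1
Why: Uncatalysed allylboration through a closed six-membered transition state is specific for the aldehyde and ignores the Weinreb amide, and the new C4 carbinol centre needs no control because it is oxidised next.

Step 5
Reactants: 5 (3S)-3-(TBS-oxy)-4-hydroxy-N-methoxy-N-methylhept-6-enamide
Product: 6 (3S)-3-(TBS-oxy)-N-methoxy-N-methyl-4-oxohept-6-enamide
Conditions: Dess–Martin periodinane, CH2Cl2, 0 °C to rt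
Reagents that add atoms: none
Why: Dess–Martin oxidation gives the C4 allyl ketone without base, so the β,γ-double bond is not drawn into conjugation and the α-silyloxy centre C3 is not epimerised.

Step 6
Reactants: 6 (3S)-3-(TBS-oxy)-N-methoxy-N-methyl-4-oxohept-6-enamide
Product: 7 (3S)-3-(2-allyl-1,3-dioxolan-2-yl)-3-(TBS-oxy)-N-methoxy-N-methylpropanamide
Conditions: Me3SiOCH2CH2OSiMe3, Me3SiOTf (0.2 equiv), CH2Cl2, −78 to −20 °C; pyridine quench
Reagents that add atoms: 1,2-bis(trimethylsilyloxy)ethane, C[Si](C)(C)OCCO[Si](C)(C)C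
Why: Noyori ketalisation works aprotically at low temperature and is driven by formation of hexamethyldisiloxane, conditions known to ketalise β,γ-unsaturated ketones without alkene migration and to spare TBS ethers.

Step 7
Reactants: 7 (3S)-3-(2-allyl-1,3-dioxolan-2-yl)-3-(TBS-oxy)-N-methoxy-N-methylpropanamide
Product: 9 (3S)-3-(TBS-oxy)-N-methoxy-N-methyl-3-[2-(2-oxoethyl)-1,3-dioxolan-2-yl]propanamide, via secondary ozonide 8 (not isolated)
Conditions: O3, CH2Cl2, −78 °C; then PPh3, −78 °C to rt
Reagents that add atoms: ozone, [O-][O+]=O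
Why: Ozonolysis with reductive work-up cleaves the only alkene present to the C6 aldehyde under neutral conditions that do not open the β-ketal.

Step 8
Reactants: 10 3-bromobut-3-en-1-ol
Product: 11 (3-bromobut-3-en-1-yloxy)(tert-butyl)dimethylsilane
Conditions: TBSCl, imidazole, CH2Cl2, rt
Reagents that add atoms: tert-butyldimethylsilyl chloride, CC(C)(C)[Si](C)(C)Cl
Why: Routine silylation of a primary alcohol masks the future C12 oxygen so that the vinyl bromide can be lithiated.

Step 9
Reactants: 11 (3-bromobut-3-en-1-yloxy)(tert-butyl)dimethylsilane; 9 the C6 aldehyde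
Product: 13 C6 allylic alcohol, (3S)-3-(TBS-oxy)-3-{2-[2-hydroxy-3-methylene-5-(TBS-oxy)pentyl]-1,3-dioxolan-2-yl}-N-methoxy-N-methylpropanamide (both C6 epimers), via vinyllithium 12 (not isolated)
Conditions: 11 (1.05 equiv), t-BuLi (2 equiv per 11), Et2O, −78 °C; then 9, −78 °C; aq. NH4Cl
Reagents that add atoms: none
Why: Bromine–lithium exchange followed by 1,2-addition forms C6–C7, since at −78 °C and with near-stoichiometric organolithium the aldehyde reacts far faster than the Weinreb amide, and the C6 carbinol centre is erased in the next step.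

Step 10
Reactants: 13 C6 allylic alcohol
Product: 14 C6 enone, (3S)-3-(TBS-oxy)-3-{2-[3-methylene-2-oxo-5-(TBS-oxy)pentyl]-1,3-dioxolan-2-yl}-N-methoxy-N-methylpropanamide
Conditions: Dess–Martin periodinane, CH2Cl2, 0 °C to rt
Reagents that add atoms: none
Why: Dess–Martin oxidation of the allylic alcohol delivers the α-substituted vinyl ketone without base, so the β-ketal is not opened by elimination.

Step 11
Reactants: 14 C6 enone
Product: 16 (Z)-C5=C6 TES dienol ether that still carries the C1 Weinreb amide, via potassium enolate 15 (not isolated)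
Conditions: KN(SiMe3)2 (1.05 equiv), THF, −78 °C; then Et3SiCl, −78 °C; cold aq. NaHCO3, chromatography on Et3N-washed silica
Reagents that add atoms: triethylsilyl chloride, CC[Si](Cl)(CC)CC
Why: Enolate formation and O-silylation are site-selective because the C6 ketone is the only ketone, can enolise only towards C5 and is several pK units more acidic than the amide, while the bulky ketal carbon C4 avoids the C7 branch and so ends up cis to oxygen, that is (Z), and the low temperature holds back β-alkoxide loss.

Step 12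
Reactants: 16 (Z)-TES dienol ether Weinreb amide
Product: 18 (S)-trienone with C9=C10 isopropenyl ketone, C3 OTBS, C4 dioxolane, (Z)-C5=C6 TES enol ether, C7=C8 methylene and C12 OTBS, via magnesium chelate 17 (not isolated)
Conditions: CH2=C(CH3)MgBr, THF, −20 to 0 °C; pH 7 phosphate buffer, used without delay
Reagents that add atoms: isopropenylmagnesium bromide, C=C(C)[Mg]Br
Why: In this Weinreb ketone synthesis the chelated tetrahedral adduct blocks a second addition and collapses only on neutral work-up, silyl enol ethers are inert to Grignard reagents, and the dienophile thus appears only after the diene is in place.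

Step 13
Reactants: 18 (S)-trienone
Product: 19 trans-fused 1-oxo-octalin (5α-H, 10β-methyl) with 3β-OTBS, C4 dioxolane, C6=C7 TES enol ether and C12 OTBS
Conditions: PhMe (0.01 M), BHT, N,O-bis(trimethylsilyl)acetamide (acid scavenger), base-washed sealed tube, 160 °C
Reagents that add atoms: none
Why: On heating, the s-cis C5=C6–C7=C8 silyloxydiene and the C9=C10 isopropenyl ketone combine in a concerted, suprafacial [4+2] cycloaddition, the closest known reaction type being the thermal intramolecular Diels–Alder reaction of 2-methyl-1,7,9-decatrien-3-ones to angular-methyl octalones. Ring B closes as the six-membered cycloadduct ring through the new C5–C10 and C8–C9 bonds, and ring A closes in the fused (type 1) mode as the tether ring, because the four atoms C1–C4 join C10 to the diene terminus C5 and can fold as a chair. The relative configuration of C5 and C10 follows from the (Z)-enol ether, which places C4 on the outside of the diene, together with the transition state that keeps the C1 carbonyl exo and the C14 methyl endo, the orientation that α-methyl enones tend to prefer; this gives the trans fusion, which is an expectation and not a certainty. The absolute sense at both centres is relayed from C3, whose silyl ether takes the equatorial site of the chair-like tether and so selects one diene face. The step needs fused rather than bridged regiochemistry, and the short tether secures it even though a 2-silyloxydiene would by itself pair C5 with C9, so the donor gives little rate help, heat is required, and Lewis acids, which would favour Mukaiyama–Michael attack of C5 on C9 or ionise the allylic ketal, are left out. High dilution, BHT and a neutral acid scavenger suppress dimerisation, polymerisation and hydrolysis of the enol ether, which survives as the C6=C7 silyl enol ether that stores the C6 oxygen and leaves C7 trigonal.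

Step 14
Reactants: 19 trans-fused 1-oxo-octalin
Product: 20 1β-alcohol of 19
Conditions: LiAlH4, Et2O, −78 to 0 °C; aq. NaOH work-up
Reagents that add atoms: none
Why: Hydride reduction by a small aprotic reagent proceeds by axial attack on the α face, away from the adjacent axial C14 methyl, and sets the equatorial 1β-hydroxyl (1R), while the enol ether keeps C6 masked and inert.

Step 15
Reactants: 20 1β-alcohol
Product: 21 1β,3β-bis(TBS) ether with C6=C7 TES enol ether
Conditions: TBSOTf, 2,6-lutidine, CH2Cl2, 0 °C
Reagents that add atoms: tert-butyldimethylsilyl triflate, CC(C)(C)[Si](C)(C)OS(=O)(=O)C(F)(F)F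
Why: Silylation with the triflate reaches the neopentyl-type C1 hydroxyl that the chloride would silylate only slowly, and the hindered base leaves ketal and enol ether intact.

Step 16
Reactants: 21 bis(TBS) ether with TES enol ether
Product: 22 6-ketone with 5α-H, 7α-H and the equatorial 7β-(2-TBS-oxyethyl) chain
Conditions: Bu4NF, AcOH (1:1), THF, −20 to 0 °C
Reagents that add atoms: none
Why: Buffered fluoride cleaves the TES enol ether much faster than any TBS alkyl ether, and the liberated enol is protonated at C7 along the axial α trajectory, which sets 7S with the side chain equatorial, the same epimer that equilibration beside the ketone would favour, without basic conditions that could open the β-ketal.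

Step 17
Reactants: 22 6-ketone
Product: 23 6α-alcohol
Conditions: Li, NH3(l), THF, EtOH, −78 °C; NH4Cl quench
Reagents that add atoms: none
Why: Dissolving-metal reduction through the ketyl is chosen because it leads to the more stable equatorial 6α-alcohol (6S), whereas hydride reagents would enter from the α face, the β face being screened by C14 and the axial ketal oxygen, and would give the axial epimer; silyl ethers and the ketal are inert.

Step 18
Reactants: 24 methyl 2-(hydroxymethyl)acrylate
Product: 25 methyl 2-[(TBDPS-oxy)methyl]acrylate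
Conditions: TBDPSCl, imidazole, CH2Cl2, rt
Reagents that add atoms: tert-butyldiphenylsilyl chloride, CC(C)(C)[Si](Cl)(c1ccccc1)c1ccccc1
Why: Routine silylation installs an acid-resistant primary silyl ether that will outlast the later acidic removal of the ketal and of the C12 TBS group.

Step 19
Reactants: 25 methyl 2-[(TBDPS-oxy)methyl]acrylate
Product: 26 2-[(TBDPS-oxy)methyl]acrylic acid
Conditions: LiOH, THF/H2O, rt; then 1 M HCl to pH 3
Reagents that add atoms: lithium hydroxide, [Li+].[OH-]
Why: Saponification of the unhindered methyl ester is faster than conjugate addition of hydroxide to the α-substituted acrylate, and the TBDPS ether is stable to aqueous base.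

Step 20
Reactants: 26 2-[(TBDPS-oxy)methyl]acrylic acid; 23 6α-alcohol
Product: 28 6α-{2-[(TBDPS-oxy)methyl]acryloyloxy} derivative of 23, via mixed anhydride 27 (not isolated)
Conditions: 26, 2,4,6-trichlorobenzoyl chloride, Et3N, PhMe, rt; then 23, DMAP, PhMe, rt to 60 °C
Reagents that add atoms: none
Why: Yamaguchi esterification acylates hindered secondary alcohols, the C6 hydroxyl is the only free one, its C–O bond is not broken so 6S is retained, and acylating now means that a free C6 hydroxyl never coexists with a C12 ester, so no lactone has to be opened later.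

Step 21
Reactants: 28 C6 ester with C4 dioxolane and C12 OTBS
Product: 29 4-ketone with free C12 hydroxyl (1β,3β-OTBS, 6α-acyloxy retained)
Conditions: p-TsOH·H2O (0.3 equiv), acetone/H2O (9:1), 40 °C
Reagents that add atoms: water, O
Why: Acid-catalysed hydrolysis removes the primary TBS ether and the dioxolane, whose ionisation relieves the syn-axial contact with C14, while the two hindered secondary TBS ethers, the TBDPS ether and the ester are much slower to react, and C3 and C5 already hold their stable equatorial and trans-fused arrangements beside the new ketone.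

Step 22
Reactants: 29 4-ketone
Product: 30 4(15)-methylene compound with free C12 hydroxyl
Conditions: Zn, CH2Br2, TiCl4 (pre-mixed in THF and aged at 0–5 °C, excess), CH2Cl2, 0 °C to rt
Reagents that add atoms: dibromomethane, BrCBr
Why: Takai–Lombardo methylenation uses a non-basic gem-dimetallic reagent that attacks ketones but not esters, so C5 and C3 are not epimerised, the β-acyloxy group is not eliminated, and the free hydroxyl merely consumes extra reagent.

Step 23
Reactants: 30 4(15)-methylene alcohol
Product: 31 C12 aldehyde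
Conditions: Dess–Martin periodinane, CH2Cl2, 0 °C to rt
Reagents that add atoms: none
Why: Dess–Martin oxidation of the only free alcohol stops at the aldehyde and tolerates the alkenes, esters and silyl ethers.

Step 24
Reactants: 31 C12 aldehyde
Product: 33 11(13)-en-12-al (α-methylene aldehyde), via Mannich base 32 (not isolated)
Conditions: CH2=NMe2+ I−, Et3N, CH2Cl2, rt
Reagents that add atoms: N,N-dimethylmethyleneiminium iodide, C=[N+](C)C.[I-]
Why: Mannich reaction of the aldehyde at C11 followed by spontaneous loss of dimethylamine is the standard mild α-methylenation of aldehydes, needs no strong base and therefore leaves the C6 acrylate ester and C7 untouched.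

Step 25
Reactants: 33 α-methylene aldehyde
Product: 34 11(13)-en-12-oic acid
Conditions: NaClO2, NaH2PO4, 2-methyl-2-butene, t-BuOH/H2O, 0 °C to rt
Reagents that add atoms: sodium chlorite, [Na+].[O-]Cl=O
Why: Pinnick oxidation converts enals to acrylic acids chemoselectively, the scavenger alkene intercepting hypochlorous acid before it can reach the C4(15) methylene.

Step 26
Reactants: 34 acrylic acid
Product: 35 fully silylated methyl ester (1β,3β-OTBS, side-chain OTBDPS)
Conditions: MeI, KHCO3, DMF, rt
Reagents that add atoms: iodomethane, CI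
Why: SN2 alkylation of the carboxylate gives the methyl ester with a base too weak to isomerise the acrylate, and avoids diazoalkanes that could add to the two acrylates.

Step 27
Reactants: 35 fully silylated methyl ester
Product: 36 target CNP0247525.1
Conditions: HF·pyridine, pyridine, THF, 0 °C to rt
Reagents that add atoms: none
Why: Global fluoride desilylation under mildly acidic conditions frees the C1, C3 and side-chain hydroxyls without acyl migration, conjugate addition or ester cleavage and touches no stereocentre.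

Compound list
1 | (S)-3-hydroxy-γ-butyrolactone | O=C1C[C@H](O)CO1 | starting material
2 | (S)-3-(TBS-oxy)-γ-butyrolactone | O=C1C[C@H](O[Si](C)(C)C(C)(C)C)CO1 | intermediate
3 | (3S)-3-(TBS-oxy)-4-hydroxy-N-methoxy-N-methylbutanamide | CON(C)C(=O)C[C@H](O[Si](C)(C)C(C)(C)C)CO | intermediate
4 | (3S)-3-(TBS-oxy)-N-methoxy-N-methyl-4-oxobutanamide | CON(C)C(=O)C[C@H](O[Si](C)(C)C(C)(C)C)C=O | intermediate
5 | (3S)-3-(TBS-oxy)-4-hydroxy-N-methoxy-N-methylhept-6-enamide, C4 epimers | CON(C)C(=O)C[C@H](O[Si](C)(C)C(C)(C)C)C(O)CC=C | intermediate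
6 | (3S)-3-(TBS-oxy)-N-methoxy-N-methyl-4-oxohept-6-enamide | CON(C)C(=O)C[C@H](O[Si](C)(C)C(C)(C)C)C(=O)CC=C | intermediate
7 | (3S)-3-(2-allyl-1,3-dioxolan-2-yl)-3-(TBS-oxy)-N-methoxy-N-methylpropanamide | CON(C)C(=O)C[C@H](O[Si](C)(C)C(C)(C)C)C1(CC=C)OCCO1 | intermediate
8 | secondary ozonide of 7 (1,2,4-trioxolane) | CON(C)C(=O)C[C@H](O[Si](C)(C)C(C)(C)C)C1(CC2OCOO2)OCCO1 | intermediate
9 | (3S)-3-(TBS-oxy)-N-methoxy-N-methyl-3-[2-(2-oxoethyl)-1,3-dioxolan-2-yl]propanamide | CON(C)C(=O)C[C@H](O[Si](C)(C)C(C)(C)C)C1(CC=O)OCCO1 | intermediate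
10 | 3-bromobut-3-en-1-ol | C=C(Br)CCO | starting material
11 | (3-bromobut-3-en-1-yloxy)(tert-butyl)dimethylsilane | C=C(Br)CCO[Si](C)(C)C(C)(C)C | intermediate
12 | 4-(TBS-oxy)but-1-en-2-yllithium | [Li]C(=C)CCO[Si](C)(C)C(C)(C)C | intermediate
13 | C6 allylic alcohol, C6 epimers | CON(C)C(=O)C[C@H](O[Si](C)(C)C(C)(C)C)C1(CC(O)C(=C)CCO[Si](C)(C)C(C)(C)C)OCCO1 | intermediate
14 | C6 enone | CON(C)C(=O)C[C@H](O[Si](C)(C)C(C)(C)C)C1(CC(=O)C(=C)CCO[Si](C)(C)C(C)(C)C)OCCO1 | intermediate
15 | potassium (Z)-enolate of 14 | CON(C)C(=O)C[C@H](O[Si](C)(C)C(C)(C)C)C1(OCCO1)/C=C(\[O-])C(=C)CCO[Si](C)(C)C(C)(C)C.[K+] | intermediate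
16 | (Z)-C5=C6 TES dienol ether, C1 Weinreb amide | CON(C)C(=O)C[C@H](O[Si](C)(C)C(C)(C)C)C1(OCCO1)/C=C(\O[Si](CC)(CC)CC)C(=C)CCO[Si](C)(C)C(C)(C)C | intermediate
17 | magnesium chelate (tetrahedral adduct at C1) | C=C(C)C(O[Mg]Br)(N(C)OC)C[C@H](O[Si](C)(C)C(C)(C)C)C1(OCCO1)/C=C(\O[Si](CC)(CC)CC)C(=C)CCO[Si](C)(C)C(C)(C)C | intermediate
18 | (S)-trienone, precursor of the key step | C=C(C)C(=O)C[C@H](O[Si](C)(C)C(C)(C)C)C1(OCCO1)/C=C(\O[Si](CC)(CC)CC)C(=C)CCO[Si](C)(C)C(C)(C)C | intermediate
19 | trans-fused 1-oxo-octalin, product of the key step | O=C1C[C@H](O[Si](C)(C)C(C)(C)C)C2(OCCO2)[C@@H]3C(O[Si](CC)(CC)CC)=C(CCO[Si](C)(C)C(C)(C)C)CC[C@@]13C | intermediate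
20 | 1β-alcohol | O[C@@H]1C[C@H](O[Si](C)(C)C(C)(C)C)C2(OCCO2)[C@@H]3C(O[Si](CC)(CC)CC)=C(CCO[Si](C)(C)C(C)(C)C)CC[C@@]13C | intermediate
21 | 1β,3β-bis(TBS) ether with C6=C7 TES enol ether | CC(C)(C)[Si](C)(C)O[C@@H]1C[C@H](O[Si](C)(C)C(C)(C)C)C2(OCCO2)[C@@H]3C(O[Si](CC)(CC)CC)=C(CCO[Si](C)(C)C(C)(C)C)CC[C@@]13C | intermediate
22 | 6-ketone, 7β side chain | CC(C)(C)[Si](C)(C)O[C@@H]1C[C@H](O[Si](C)(C)C(C)(C)C)C2(OCCO2)[C@@H]3C(=O)[C@H](CCO[Si](C)(C)C(C)(C)C)CC[C@@]13C | intermediate
23 | 6α-alcohol | CC(C)(C)[Si](C)(C)O[C@@H]1C[C@H](O[Si](C)(C)C(C)(C)C)C2(OCCO2)[C@@H]3[C@@H](O)[C@H](CCO[Si](C)(C)C(C)(C)C)CC[C@@]13C | intermediate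
24 | methyl 2-(hydroxymethyl)acrylate | C=C(CO)C(=O)OC | starting material
25 | methyl 2-[(TBDPS-oxy)methyl]acrylate | C=C(CO[Si](c1ccccc1)(c1ccccc1)C(C)(C)C)C(=O)OC | intermediate
26 | 2-[(TBDPS-oxy)methyl]acrylic acid | C=C(CO[Si](c1ccccc1)(c1ccccc1)C(C)(C)C)C(=O)O | intermediate
27 | mixed anhydride of 26 with 2,4,6-trichlorobenzoic acid | C=C(CO[Si](c1ccccc1)(c1ccccc1)C(C)(C)C)C(=O)OC(=O)c1c(Cl)cc(Cl)cc1Cl | intermediate
28 | C6 ester with C4 dioxolane and C12 OTBS | CC(C)(C)[Si](C)(C)O[C@@H]1C[C@H](O[Si](C)(C)C(C)(C)C)C2(OCCO2)[C@@H]3[C@@H](OC(=O)C(=C)CO[Si](c4ccccc4)(c4ccccc4)C(C)(C)C)[C@H](CCO[Si](C)(C)C(C)(C)C)CC[C@@]13C | intermediate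
29 | 4-ketone with free C12 hydroxyl | CC(C)(C)[Si](C)(C)O[C@@H]1C[C@H](O[Si](C)(C)C(C)(C)C)C(=O)[C@@H]2[C@@H](OC(=O)C(=C)CO[Si](c3ccccc3)(c3ccccc3)C(C)(C)C)[C@H](CCO)CC[C@@]12C | intermediate
30 | 4(15)-methylene alcohol | CC(C)(C)[Si](C)(C)O[C@@H]1C[C@H](O[Si](C)(C)C(C)(C)C)C(=C)[C@@H]2[C@@H](OC(=O)C(=C)CO[Si](c3ccccc3)(c3ccccc3)C(C)(C)C)[C@H](CCO)CC[C@@]12C | intermediate
31 | C12 aldehyde | CC(C)(C)[Si](C)(C)O[C@@H]1C[C@H](O[Si](C)(C)C(C)(C)C)C(=C)[C@@H]2[C@@H](OC(=O)C(=C)CO[Si](c3ccccc3)(c3ccccc3)C(C)(C)C)[C@H](CC=O)CC[C@@]12C | intermediate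
32 | Mannich base (C11 dimethylaminomethyl aldehyde, C11 epimers) | CC(C)(C)[Si](C)(C)O[C@@H]1C[C@H](O[Si](C)(C)C(C)(C)C)C(=C)[C@@H]2[C@@H](OC(=O)C(=C)CO[Si](c3ccccc3)(c3ccccc3)C(C)(C)C)[C@H](C(CN(C)C)C=O)CC[C@@]12C | intermediate
33 | 11(13)-en-12-al | CC(C)(C)[Si](C)(C)O[C@@H]1C[C@H](O[Si](C)(C)C(C)(C)C)C(=C)[C@@H]2[C@@H](OC(=O)C(=C)CO[Si](c3ccccc3)(c3ccccc3)C(C)(C)C)[C@H](C(=C)C=O)CC[C@@]12C | intermediate
34 | 11(13)-en-12-oic acid | CC(C)(C)[Si](C)(C)O[C@@H]1C[C@H](O[Si](C)(C)C(C)(C)C)C(=C)[C@@H]2[C@@H](OC(=O)C(=C)CO[Si](c3ccccc3)(c3ccccc3)C(C)(C)C)[C@H](C(=C)C(=O)O)CC[C@@]12C | intermediate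
35 | fully silylated methyl ester | CC(C)(C)[Si](C)(C)O[C@@H]1C[C@H](O[Si](C)(C)C(C)(C)C)C(=C)[C@@H]2[C@@H](OC(=O)C(=C)CO[Si](c3ccccc3)(c3ccccc3)C(C)(C)C)[C@H](C(=C)C(=O)OC)CC[C@@]12C | intermediate
36 | CNP0247525.1, methyl 1β,3β-dihydroxy-6α-[2-(hydroxymethyl)acryloyloxy]eudesma-4(15),11(13)-dien-12-oate (1R,3S,5S,6S,7S,10R) | C=C(CO)C(=O)O[C@@H]1[C@H]2C(=C)[C@@H](O)C[C@@H](O)[C@]2(C)CC[C@H]1C(=C)C(=O)OC | target

Total step count: 27. Longest linear sequence: 24 steps (steps 1–7, 9–17 and 20–27).

Steps most likely to fail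

Step 13. The cycloaddition joins a diene terminus that bears a fully substituted ketal carbon to a fully substituted dienophile carbon, in the orientation that the silyloxy group does not assist. It may therefore be slow enough for the allylic ketal and the enol ether to decay. Folding with the C1 carbonyl endo may also compete and give cis ring fusion.

The fallback sets out from 18 and comes back at 22, and it uses the cis material instead of discarding it. The cis-fused adduct F1 (5β-H, same C10 configuration as 19) is treated with buffered Bu4NF to give the cis-1,6-dione F2. DBU in toluene then epimerises C5 (and C7) through the C6 enolate to the trans-1,6-dione F3, the direction known from 5β- to 5α-6-oxo steroids. NaBH4 in MeOH/CH2Cl2 at low temperature reduces the much less crowded C1 ketone from the α face to the 1β-hydroxy-6-ketone F4. TBSOTf with 2,6-lutidine converts F4 into 22. A cis adduct of opposite C10 configuration would not be rescued in this way.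

Step 17. Protonation of the ketyl-derived species may not follow product stability, or enolisation may return ketone. Either outcome gives poor selectivity between the equatorial and the axial C6 alcohol.

The fallback sets out from 21 and comes back at 23, and it sets C6 and C7 together by a syn addition instead of a carbonyl reduction. CsF and PhNTf2 in DME turn the regiodefined TES enol ether into the C6=C7 enol triflate F5. Pd(OAc)2, PPh3, HCO2H and Bu3N in DMF reduce F5 to the C6=C7 alkene F6. BH3·THF then adds from the α face, the β face being screened by C14 and the axial ketal oxygen, with boron on C6 and hydrogen on C7. Oxidation with NaOH/H2O2 proceeds with retention and gives 23 with 6α-OH and 7α-H.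

Step 21. Ketal cleavage beside two oxygenated carbons may be slower than expected. Once the C4 ketone is free, the C6 acyloxy group lies β to it, so forcing the hydrolysis may cause loss of the ester by elimination. The preceding acylation next to the ketal is also the most crowded one of the route.

The fallback sets out from 23 and comes back at 30. It changes the order, so that C4 is unmasked and methylenated before any ester is present and stronger acid can be tolerated. p-TsOH in wet acetone gives the 6α,12-dihydroxy-4-ketone F7. Zn/CH2Br2/TiCl4 gives the 4(15)-methylene diol F8. TBSCl with imidazole silylates only the primary hydroxyl to give the C12 TBS ether F9. Yamaguchi esterification with 26 gives the C6 ester F10. Pyridine-buffered HF·pyridine at 0 °C then removes the primary TBS ether selectively to give 30.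

Further compounds
F1 | step 13 | cis-fused adduct (5β-H, 10β-methyl) | O=C1C[C@H](O[Si](C)(C)C(C)(C)C)C2(OCCO2)[C@H]3C(O[Si](CC)(CC)CC)=C(CCO[Si](C)(C)C(C)(C)C)CC[C@@]13C
F2 | step 13 | cis-1,6-dione (C7 epimers) | O=C1C[C@H](O[Si](C)(C)C(C)(C)C)C2(OCCO2)[C@H]3C(=O)C(CCO[Si](C)(C)C(C)(C)C)CC[C@@]13C
F3 | step 13 | trans-1,6-dione | O=C1C[C@H](O[Si](C)(C)C(C)(C)C)C2(OCCO2)[C@@H]3C(=O)[C@H](CCO[Si](C)(C)C(C)(C)C)CC[C@@]13C
F4 | step 13 | 1β-hydroxy-6-ketone | O[C@@H]1C[C@H](O[Si](C)(C)C(C)(C)C)C2(OCCO2)[C@@H]3C(=O)[C@H](CCO[Si](C)(C)C(C)(C)C)CC[C@@]13C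
F5 | step 17 | C6=C7 enol triflate | CC(C)(C)[Si](C)(C)O[C@@H]1C[C@H](O[Si](C)(C)C(C)(C)C)C2(OCCO2)[C@@H]3C(OS(=O)(=O)C(F)(F)F)=C(CCO[Si](C)(C)C(C)(C)C)CC[C@@]13C
F6 | step 17 | C6=C7 alkene | CC(C)(C)[Si](C)(C)O[C@@H]1C[C@H](O[Si](C)(C)C(C)(C)C)C2(OCCO2)[C@@H]3C=C(CCO[Si](C)(C)C(C)(C)C)CC[C@@]13C
F7 | step 21 | 6α,12-dihydroxy-4-ketone | CC(C)(C)[Si](C)(C)O[C@@H]1C[C@H](O[Si](C)(C)C(C)(C)C)C(=O)[C@@H]2[C@@H](O)[C@H](CCO)CC[C@@]12C
F8 | step 21 | 4(15)-methylene diol | CC(C)(C)[Si](C)(C)O[C@@H]1C[C@H](O[Si](C)(C)C(C)(C)C)C(=C)[C@@H]2[C@@H](O)[C@H](CCO)CC[C@@]12C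
F9 | step 21 | C12 TBS ether with free 6α-hydroxyl | CC(C)(C)[Si](C)(C)O[C@@H]1C[C@H](O[Si](C)(C)C(C)(C)C)C(=C)[C@@H]2[C@@H](O)[C@H](CCO[Si](C)(C)C(C)(C)C)CC[C@@]12C
F10 | step 21 | C6 ester with C12 OTBS and 4(15)-methylene | CC(C)(C)[Si](C)(C)O[C@@H]1C[C@H](O[Si](C)(C)C(C)(C)C)C(=C)[C@@H]2[C@@H](OC(=O)C(=C)CO[Si](c3ccccc3)(c3ccccc3)C(C)(C)C)[C@H](CCO[Si](C)(C)C(C)(C)C)CC[C@@]12C
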